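The runs are calculated from invented constants; noise was put on by code.

Which of the five flasks holds the most target at 6.0 min, and how much do the first and the last hold?

| flask | substrate | enzyme | remark | time |
|---|---|---|---|---|
| epsilon | 0.050 M (in portions, 4) | 0.0016 mol% | run made earlier; portions every 3.0 s |  |
| eta | 0.050 M (in portions, 4) | 0.014 mol% | run made earlier; portions every 3.0 s |  |
| winter | 0.050 M (in portions, 4) | 0.003 mol% | the portions of substrate follow each other after 3.0 s, the first at the start | 6.0 min |
| dawn | 0.050 M (in portions, 4) | 0.013 mol% | the portions of substrate follow each other after 3.0 s, the first at the start | 6.0 min |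
| noon | 0.050 M (in portions, 4) | 0.02 mol% | the portions of substrate follow each other after 3.0 s, the first at the start | 6.0 min |
| spring | 0.050 M (in portions, 4) | 0.006 mol% | the portions of substrate follow each other after 3.0 s, the first at the start | 6.0 min |
| dusk | 0.050 M (in portions, 4) | 0.004 mol% | the portions of substrate follow each other after 3.0 s, the first at the start | 6.0 min |

- epsilon (time / min: target / %): 0.250: 16.0; 0.417: 29.7; 0.833: 49.8; 1.50: 65.0; 3.00: 75.3
- eta (time / min: target / %): 0.250: 61.7; 0.833: 76.7; 1.33: 73.2; 2.00: 68.8; 3.00: 65.4

(standard deviation of a reading: 0.3 percentage points)

1. the flasks by amount of target, in percent of the substrate charged, highest first, at 6.0 min (winter / dawn / noon / spring / dusk)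
2. the amount of target, in percent of the substrate charged of the flask you put first, at 6.0 min
3. the amount of target, in percent of the substrate charged of the flask you put last, at 6.0 min

- the analysis behind the earlier runs scatters by 0.3 percentage points, standard deviation

For the bench: each flask holds enzyme with substrate fed in 4 portions 3.0 s apart, and target forms, but it does not stay. Eta reads 76.7% at 0.833 min, then 73.2% at 1.33 min and 65.4% at 3.00 min. Taking dose as enzyme loading times time, eta loses 22 percentage points between those last two readings for each tenfold of dose; this loss per decade of dose is the dose slope. Winter's dose at 6.0 min is larger than the dose at eta's peak reading, so the own reckoning here counts from eta's last reading along this slope. It expects 73.5% in winter and 55.3% in noon, the latter an extrapolation, since noon's dose is larger than eta's last. By this slope, raising the loading from winter's to spring's costs 6.6 points.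

The forecast, with the enzyme “essentially dead by 6 min”, gives dusk > winter > spring > dawn > noon, with 79% first and 56% last; the reckoning above puts winter first, not dusk.

The flasks give winter > dusk > spring > dawn > noon, with 72.8% in winter and 57.8% in noon.

    substrate + enzyme → target + enzyme, rate k1*[substrate]^2*[enzyme]/(1 + ([substrate]/Kh1)^2) (0.0743 M, k = 7.43 × 10⁵ /M²/s)
    2 enzyme → spent catalyst (k = 577 /M/s)
    target + enzyme ⇌ isomer of the product + enzyme, rate k3*[enzyme]*[target] forward; the back reaction follows from the equilibrium constant (K = 0.818, k = 888 /M/s)

At 6.00 min, winter still holds 61.6% of its enzyme. From winter's 72.8%, the dose slope takes the noon recipe cut to 0.005 mol% of enzyme to 67.9%, and that flask stands at 67.9%.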